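**Plan**

- Retrosynthesis, last cut: the C4(=C18H2)–C5(OOH) unit is the Schenck-ene image of a (4E)-C4=C5 olefin whose C18 methyl lies cis to C6, so removing O2 leads back to ovatodiolide.
- Next cut: C4=C5 (14-membered ring) and C8=C9 (butenolide ring O–C19–C8=C9–C10) are cut together as two ethylene-releasing metatheses. This works because C4 and C5 each end a saturated two-carbon arm (C2–C3, C6–C7) and C8/C9 are linked only through the C19 ester, so all four can be carried as plain terminal olefin carbons.
- Further cuts: C1–C14 and O–C16 (allylboration/lactonisation), the C19–O ester, and C12–C20/C13–C14 (carboalumination/hydroxymethylation).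
- Forward: (R)-epichlorohydrin gives the west enal ester (C5–C14, C19); methallyl chloride gives the east (Z)-allylboronate (C1–C4, C15–C18). Their union builds the trans α-methylene-γ-butyrolactone; one Ru charge then closes the butenolide and the carbocycle at C4=C5; singlet oxygen finishes.
- Stereochemistry: C10 from the chiral pool; C14 and C1 from a catalyst-controlled chair allylboration ((Z)-boronate → anti → trans lactone); 12E from syn-carboalumination; 4E in the metathesis; C5 from peripheral attack of singlet oxygen on the macrocycle.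

Key step: step 13

Remark: cembrane numbering is used (C1 = ring-fusion carbon bearing C15, C14 = lactone O–CH, C10 = butenolide O–CH, C18 = carbon on C4, C19 = butenolide carbonyl), the target is (1R,5R,10R,14S) as its SMILES defines, and (R)-TRIP is assumed to show with boronate 24 the Re-face sense it shows with simple pinacol allylboronates.

**Route**

Step 1
Reactants: 1 (R)-epichlorohydrin; 2 ethynyltrimethylsilane
Product: 4 (2R)-1-chloro-5-(trimethylsilyl)pent-4-yn-2-ol, via lithium (trimethylsilyl)acetylide 3 (not isolated)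
Conditions: n-BuLi, THF, −78 °C; BF3·OEt2; then 1, −78 °C; aqueous work-up
Reagents that add atoms: none
Why: Lewis acid-promoted epoxide alkynylation, in which the acetylide should open the BF3-activated epoxide at its unsubstituted carbon by SN2, leaving the C–Cl bond and the carbinol centre (future C10) untouched.

Step 2
Reactants: 4 (2R)-1-chloro-5-(trimethylsilyl)pent-4-yn-2-ol
Product: 6 (3R)-6-(trimethylsilyl)hex-1-en-5-yn-3-ol, via terminal epoxide 5 (not isolated)
Conditions: Me3S+ I− (3.5 equiv), n-BuLi (3.3 equiv), THF, −10 °C → rt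
Reagents that add atoms: trimethylsulfonium iodide, C[S+](C)C.[I-]
Why: Base should close the chlorohydrin to the terminal epoxide, which dimethylsulfonium methylide opens at CH2 and converts by ylide-mediated loss of dimethyl sulfide into the vinyl carbinol (one-carbon epoxide-to-allylic-alcohol homologation), the C–O stereocentre never being broken.

Step 3
Reactants: 6 (3R)-6-(trimethylsilyl)hex-1-en-5-yn-3-ol
Product: 7 (3R)-hex-1-en-5-yn-3-ol
Conditions: K2CO3 (cat.), MeOH, rt
Reagents that add atoms: none
Why: Methoxide-mediated protodesilylation of an alkynylsilane should free the terminal alkyne without affecting the allylic alcohol.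

Step 4
Reactants: 7 (3R)-hex-1-en-5-yn-3-ol
Product: 9 (2E,5R)-3-methylhepta-2,6-diene-1,5-diol, via alkenylalane 8 (not isolated)
Conditions: Me3Al (3 equiv), Cp2ZrCl2 (0.3 equiv), CH2Cl2, 0 °C → rt; then n-BuLi, THF, −78 °C; (CH2O)n, → rt; aqueous Rochelle salt
Reagents that add atoms: trimethylaluminium, C[Al](C)C; paraformaldehyde, monomer C=O
Why: Negishi carboalumination should add Me–Al syn across the terminal alkyne (methyl to the internal carbon, vinyl group inert with Cp2ZrCl2), and the alkenylalanate is hydroxymethylated with retention, which fixes the 12E olefin.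

Step 5
Reactants: 9 (2E,5R)-3-methylhepta-2,6-diene-1,5-diol
Product: 10 (2E,5R)-5-hydroxy-3-methylhepta-2,6-dienal
Conditions: TEMPO (10 mol%), PhI(OAc)2 (1.1 equiv), CH2Cl2, rt
Reagents that add atoms: none
Why: Oxoammonium oxidation is strongly selective for the primary allylic alcohol over the secondary vinyl carbinol and should stop at the enal without E/Z erosion.

Step 6
Reactants: 11 ethyl 2-(bromomethyl)prop-2-enoate; 12 allylmagnesium bromide
Product: 13 ethyl 2-methylidenehex-5-enoate
Conditions: CuI (10 mol%), THF, −78 → 0 °C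
Reagents that add atoms: none
Why: Copper-catalysed allylic substitution of the 2-(bromomethyl)acrylate by the allyl Grignard reagent (SN2′ and SN2 give the same skeleton) should outrun carbonyl addition at low temperature.

Step 7
Reactants: 13 ethyl 2-methylidenehex-5-enoate
Product: 14 2-methylidenehex-5-enoic acid
Conditions: LiOH, THF/H2O, rt; then aqueous HCl
Reagents that add atoms: lithium hydroxide, [Li+].[OH-]
Why: Ester saponification; the α-substituted acrylate is a poor Michael acceptor for hydroxide at room temperature.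

Step 8
Reactants: 10 (2E,5R)-5-hydroxy-3-methylhepta-2,6-dienal; 14 2-methylidenehex-5-enoic acid
Product: 15 (3R,5E)-5-methyl-7-oxohepta-1,5-dien-3-yl 2-methylidenehex-5-enoate
Conditions: DCC, DMAP (cat.), CH2Cl2, 0 °C → rt
Reagents that add atoms: none
Why: Steglich esterification should acylate the only hydroxyl group under neutral conditions, with the enal and the C10 centre (no C–O cleavage) unaffected.

Step 9
Reactants: 16 trimethyl(prop-1-yn-1-yl)silane; 17 3-chloro-2-methylprop-1-ene
Product: 19 trimethyl(5-methylhex-5-en-1-yn-1-yl)silane, via lithiated silylpropyne 18 (not isolated)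
Conditions: n-BuLi, THF, −78 → −20 °C; then 17, −78 °C → rt
Reagents that add atoms: none
Why: Propargylic lithiation of the silyl-capped propyne followed by SN2 alkylation at the propargyl terminus (the silyl group disfavours allenyl attack, and SN2/SN2′ on the symmetrical methallyl unit give the same product).

Step 10
Reactants: 19 trimethyl(5-methylhex-5-en-1-yn-1-yl)silane
Product: 21 methyl 6-methylhept-6-en-2-ynoate, via lithium acetylide 20 (not isolated)
Conditions: MeLi·LiBr, THF, 0 °C → rt; then ClCO2Me, −78 °C
Reagents that add atoms: methyl chloroformate, COC(=O)Cl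
Why: Methyllithium should cleave the alkynyl C–Si bond to the lithium acetylide, which is C-acylated in the same flask by the chloroformate.

Step 11
Reactants: 21 methyl 6-methylhept-6-en-2-ynoate; 22 2-(iodomethyl)-4,4,5,5-tetramethyl-1,3,2-dioxaborolane
Product: 24 methyl (2Z)-6-methyl-2-[(4,4,5,5-tetramethyl-1,3,2-dioxaborolan-2-yl)methyl]hepta-2,6-dienoate, via α-aluminio enoate 23 (not isolated)
Conditions: i-Bu2AlH (1.1 equiv), HMPA, THF, 0 °C; then 22, rt
Reagents that add atoms: none
Why: Conjugate hydroalumination should add H–Al syn across the ynoate, and alkylation of the α-aluminio enoate by the iodomethylboronate with retention places the C2 chain cis to the ester and trans to CH2B, giving the (Z)-2-(alkoxycarbonyl)allylboronate.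

Step 12
Reactants: 15 (3R,5E)-5-methyl-7-oxohepta-1,5-dien-3-yl 2-methylidenehex-5-enoate; 24 the (2Z)-allylboronate
Product: 26 (3R,5E)-5-methyl-6-[(2S,3R)-4-methylidene-3-(3-methylbut-3-en-1-yl)-5-oxooxolan-2-yl]hexa-1,5-dien-3-yl 2-methylidenehex-5-enoate, via pinacol borate adduct 25 (not isolated)
Conditions: (R)-TRIP [(R)-3,3′-bis(2,4,6-triisopropylphenyl)-1,1′-binaphthyl-2,2′-diyl hydrogen phosphate] (10 mol%), 4 Å MS, toluene, 0 °C → rt; then PPTS (cat.), 40 °C
Reagents that add atoms: none
Why: Chiral phosphoric acid-catalysed allylboration through a closed chair transition state, in which the (Z)-boronate holds the C2 chain equatorial to give the anti adduct (14S and 1R after catalyst-controlled Re-face addition to the enal), which should lactonise by acyl transfer under acid too mild to ionise the allylic C14–O bond, giving the trans α-methylene-γ-butyrolactone.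

Step 13
Reactants: 26 the lactone pentaene ester
Product: 28 ovatodiolide, (1R,10R,14S,4E,12E)-cembra-4,8,12,15(17)-tetraene-16,14:19,10-diolide, via butenolide triene 27 (not isolated)
Conditions: second-generation Hoveyda–Grubbs catalyst, RuCl2(H2IMes)(=CH-C6H4-2-O-i-Pr) (2 × 7.5 mol%), 1,4-benzoquinone (20 mol%), toluene (1 mM), 80 °C, Ar sparge
Reagents that add atoms: none
Why: Olefin metathesis by [2+2]/retro-[2+2] through ruthenacyclobutanes: the alkylidene formed at the C9 vinyl group should close on the acrylate C8=CH2 to give the five-membered butenolide ring (O, C19, C8, C9, C10; ring-closing metathesis of an allylic acrylate, ethylene lost), and the alkylidene formed at the C5 vinyl group then closes on the 1,1-disubstituted C4=CH2 to give the 14-membered carbocycle (macrocyclic ring-closing metathesis, second ethylene lost). The closest known reaction types are Ru–NHC ring-closing metathesis of α-substituted acrylates of allylic alcohols to butenolides and macrocyclic ring-closing metathesis forming a methyl-bearing trisubstituted olefin. No stereocentre is created, and C1, C10 and C14 are remote from the reacting carbons; the one new stereo-element is the C4=C5 geometry. The 4E isomer is needed and is expected to prevail because in the metallacycle the C6 chain on the alkylidene carbon sits anti to the larger C3 chain (syn to the small C18 methyl) on C4, and because the all-E 4,8,12-triene is the less strained arrangement of the bridged 14-membered ring. Pairing is secured by the substrate: acrylate with isopropenyl would need a tetrasubstituted olefin, C5 with C9 an eight-membered lactone far slower than five-ring closure, C9 with C4 a strained ten-membered ring, and the α-methylene lactone and the C12=C13 olefin are too hindered or electron-poor to engage, while high dilution suppresses dimerisation.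

Step 14
Reactants: 28 ovatodiolide
Product: 29 4-methylene-5β-hydroperoxyovatodiolide
Conditions: O2, tetraphenylporphyrin (1 mol%), white LED, CH2Cl2, −20 °C; no reductive work-up
Reagents that add atoms: dioxygen, O=O
Why: Schenck ene reaction, in which singlet oxygen should choose the electron-rich C4=C5 olefin (C12=C13 is deactivated by its allylic acyloxy group, the enoates are inert), abstract hydrogen on the disubstituted side from the freely rotating C18 methyl (cis effect) so that oxygen bonds to C5 and the olefin shifts to C4=C18, and attack the peripheral face of the macrocycle to set the 5R (5β) centre.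

**Compound list**

1 | (R)-epichlorohydrin, (2R)-2-(chloromethyl)oxirane | ClC[C@H]1CO1 | starting material
2 | ethynyltrimethylsilane | C#C[Si](C)(C)C | starting material
3 | lithium (trimethylsilyl)acetylide | [Li]C#C[Si](C)(C)C | intermediate
4 | (2R)-1-chloro-5-(trimethylsilyl)pent-4-yn-2-ol | ClC[C@H](O)CC#C[Si](C)(C)C | intermediate
5 | (2R)-2-[3-(trimethylsilyl)prop-2-yn-1-yl]oxirane | C1[C@H](O1)CC#C[Si](C)(C)C | intermediate
6 | (3R)-6-(trimethylsilyl)hex-1-en-5-yn-3-ol | C=C[C@H](O)CC#C[Si](C)(C)C | intermediate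
7 | (3R)-hex-1-en-5-yn-3-ol | C=C[C@H](O)CC#C | intermediate
8 | {[(3R,5E)-6-(dimethylalumanyl)-5-methylhexa-1,5-dien-3-yl]oxy}dimethylalumane | C=C[C@H](O[Al](C)C)C/C(C)=C/[Al](C)C | intermediate
9 | (2E,5R)-3-methylhepta-2,6-diene-1,5-diol | C=C[C@H](O)C/C(C)=C/CO | intermediate
10 | (2E,5R)-5-hydroxy-3-methylhepta-2,6-dienal | C=C[C@H](O)C/C(C)=C/C=O | intermediate
11 | ethyl 2-(bromomethyl)prop-2-enoate | C=C(CBr)C(=O)OCC | starting material
12 | allylmagnesium bromide | C=CC[Mg]Br | starting material
13 | ethyl 2-methylidenehex-5-enoate | C=CCCC(=C)C(=O)OCC | intermediate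
14 | 2-methylidenehex-5-enoic acid | C=CCCC(=C)C(=O)O | intermediate
15 | (3R,5E)-5-methyl-7-oxohepta-1,5-dien-3-yl 2-methylidenehex-5-enoate | C=C[C@H](OC(=O)C(=C)CCC=C)C/C(C)=C/C=O | intermediate
16 | trimethyl(prop-1-yn-1-yl)silane | CC#C[Si](C)(C)C | starting material
17 | 3-chloro-2-methylprop-1-ene (methallyl chloride) | C=C(C)CCl | starting material
18 | [3-(trimethylsilyl)prop-2-yn-1-yl]lithium | [Li]CC#C[Si](C)(C)C | intermediate
19 | trimethyl(5-methylhex-5-en-1-yn-1-yl)silane | C=C(C)CCC#C[Si](C)(C)C | intermediate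
20 | (5-methylhex-5-en-1-yn-1-yl)lithium | [Li]C#CCCC(C)=C | intermediate
21 | methyl 6-methylhept-6-en-2-ynoate | C=C(C)CCC#CC(=O)OC | intermediate
22 | 2-(iodomethyl)-4,4,5,5-tetramethyl-1,3,2-dioxaborolane | ICB1OC(C)(C)C(C)(C)O1 | starting material
23 | methyl (2E)-2-(diisobutylalumanyl)-6-methylhepta-2,6-dienoate | COC(=O)/C([Al](CC(C)C)CC(C)C)=C\CCC(C)=C | intermediate
24 | methyl (2Z)-6-methyl-2-[(4,4,5,5-tetramethyl-1,3,2-dioxaborolan-2-yl)methyl]hepta-2,6-dienoate | COC(=O)/C(CB1OC(C)(C)C(C)(C)O1)=C\CCC(C)=C | intermediate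
25 | methyl (3R,4S,5E,8R)-6-methyl-2-methylidene-3-(3-methylbut-3-en-1-yl)-8-[(2-methylidenehex-5-enoyl)oxy]-4-[(4,4,5,5-tetramethyl-1,3,2-dioxaborolan-2-yl)oxy]deca-5,9-dienoate | COC(=O)C(=C)[C@@H](CCC(C)=C)[C@@H](OB1OC(C)(C)C(C)(C)O1)/C=C(\C)C[C@H](C=C)OC(=O)C(=C)CCC=C | intermediate
26 | (3R,5E)-5-methyl-6-[(2S,3R)-4-methylidene-3-(3-methylbut-3-en-1-yl)-5-oxooxolan-2-yl]hexa-1,5-dien-3-yl 2-methylidenehex-5-enoate | C=C1C(=O)O[C@@H](/C=C(\C)C[C@H](C=C)OC(=O)C(=C)CCC=C)[C@@H]1CCC(C)=C | intermediate
27 | (5R)-3-(but-3-en-1-yl)-5-{(2E)-2-methyl-3-[(2S,3R)-4-methylidene-3-(3-methylbut-3-en-1-yl)-5-oxooxolan-2-yl]prop-2-en-1-yl}furan-2(5H)-one | C=C1C(=O)O[C@@H](/C=C(\C)C[C@@H]2C=C(CCC=C)C(=O)O2)[C@@H]1CCC(C)=C | intermediate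
28 | ovatodiolide, (1R,10R,14S,4E,12E) | C=C1C(=O)O[C@H]2/C=C(\C)C[C@@H]3C=C(CC/C=C(\C)CC[C@H]12)C(=O)O3 | intermediate
29 | 4-methylene-5β-hydroperoxyovatodiolide, (1R,5R,10R,14S,12E) | C=C1C(=O)O[C@H]2/C=C(\C)C[C@@H]3C=C(CC[C@@H](OO)C(=C)CC[C@H]12)C(=O)O3 | target

**Summary**

Total steps: 14. Longest linear sequence: 9 (steps 1–5, 8, 12, 13, 14).

Steps most likely to fail, riskiest first:

1. Step 13. The C4=C5 olefin may form as an E/Z mixture, or the four terminal olefins may pair wrongly. The fallback sets out from 16 and 15 and returns at 28; it encodes the geometry in the substrate and separates the two closures. Lithiated 16 (18) is alkylated with commercial (E)-1-bromo-2-methylbut-2-ene to give trimethyl[(5E)-5-methylhept-5-en-1-yn-1-yl]silane F1. MeLi·LiBr converts it into [(5E)-5-methylhept-5-en-1-yn-1-yl]lithium F2, and ClCO2Me gives methyl (6E)-6-methyloct-6-en-2-ynoate F3. i-Bu2AlH/HMPA gives methyl (2E,6E)-2-(diisobutylalumanyl)-6-methylocta-2,6-dienoate F4, and 22 gives methyl (2Z,6E)-6-methyl-2-[(4,4,5,5-tetramethyl-1,3,2-dioxaborolan-2-yl)methyl]octa-2,6-dienoate F5. Addition to 15 under the conditions of step 12 gives the pinacol borate adduct bearing the (3E)-3-methylpent-3-en-1-yl chain F6 and then (3R,5E)-5-methyl-6-{(2S,3R)-4-methylidene-3-[(3E)-3-methylpent-3-en-1-yl]-5-oxooxolan-2-yl}hexa-1,5-dien-3-yl 2-methylidenehex-5-enoate F7. Second-generation Grubbs catalyst in CH2Cl2 at 40 °C should close only the butenolide, since the trisubstituted E-olefin does not engage, to give (5R)-3-(but-3-en-1-yl)-5-{(2E)-2-methyl-3-[(2S,3R)-4-methylidene-3-[(3E)-3-methylpent-3-en-1-yl]-5-oxooxolan-2-yl]prop-2-en-1-yl}furan-2(5H)-one F8. A molybdenum monoaryloxide pyrrolide alkylidene, Mo(NC6F5)(CHCMe2Ph)(2,5-Me2C4H2N)(OAr) with Ar = 2,6-bis(2,4,6-triisopropylphenyl)phenyl, in benzene at rt under reduced pressure, then effects stereoretentive macrocyclic ring-closing metathesis. The E geometry of the C4 terminus is carried into the ring with loss of propene, giving 28.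

2. Step 14. Hydrogen abstraction may occur from C6 instead of C18 (tertiary 4-hydroperoxide), or oxygen may be delivered to the wrong face. The fallback sets out from 28 and returns at 29; it replaces the pericyclic oxygenation by an ionic two-step sequence. Ene-type chlorination with HOCl (Ca(OCl)2, CO2, CH2Cl2/H2O, 0 °C) should put chlorine on C5 and shift the olefin to C4=C18 by loss of a C18 proton, giving (5R)-5-chloro-4-methylidene-4,5-dihydroovatodiolide F9 (its C5 epimer serves equally). Silver-assisted perhydrolysis (AgOCOCF3, anhydrous H2O2 in Et2O, 0 °C) then ionises the allylic chloride, and hydrogen peroxide should enter at the secondary terminus from the ring periphery to give 29.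

3. Step 12. The ester-bearing boronate may add slowly through a poorly organised pathway, with low control of the aldehyde face. The fallback sets out from 21 and 15 and returns at 26; it moves the chiral information from the catalyst onto boron. Alane 23 (from 21 as in step 11) is trapped with trans-2-(bromomethyl)-4,5-dicyclohexyl-1,3,2-dioxaborolane F10, made from commercial diisopropyl (bromomethyl)boronate and chiral 1,2-dicyclohexylethane-1,2-diol (enantiomer chosen for the configuration of 26). This gives methyl (2Z)-2-[(trans-4,5-dicyclohexyl-1,3,2-dioxaborolan-2-yl)methyl]-6-methylhepta-2,6-dienoate F11. Its Sc(OTf)3-catalysed addition to 15 (toluene, −78 °C) is reagent-controlled through the same chair and gives the dicyclohexylethanediol borate adduct F12, which PPTS lactonises to 26. Both enantiomers of the diol are equally available.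

**Further compounds**

F1 | step 13 | trimethyl[(5E)-5-methylhept-5-en-1-yn-1-yl]silane | C/C=C(\C)CCC#C[Si](C)(C)C
F2 | step 13 | [(5E)-5-methylhept-5-en-1-yn-1-yl]lithium | [Li]C#CCC/C(C)=C/C
F3 | step 13 | methyl (6E)-6-methyloct-6-en-2-ynoate | COC(=O)C#CCC/C(C)=C/C
F4 | step 13 | methyl (2E,6E)-2-(diisobutylalumanyl)-6-methylocta-2,6-dienoate | COC(=O)/C([Al](CC(C)C)CC(C)C)=C\CC/C(C)=C/C
F5 | step 13 | methyl (2Z,6E)-6-methyl-2-[(4,4,5,5-tetramethyl-1,3,2-dioxaborolan-2-yl)methyl]octa-2,6-dienoate | COC(=O)/C(CB1OC(C)(C)C(C)(C)O1)=C\CC/C(C)=C/C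
F6 | step 13 | methyl (3R,4S,5E,8R)-6-methyl-2-methylidene-3-[(3E)-3-methylpent-3-en-1-yl]-8-[(2-methylidenehex-5-enoyl)oxy]-4-[(4,4,5,5-tetramethyl-1,3,2-dioxaborolan-2-yl)oxy]deca-5,9-dienoate | COC(=O)C(=C)[C@@H](CC/C(C)=C/C)[C@@H](OB1OC(C)(C)C(C)(C)O1)/C=C(\C)C[C@H](C=C)OC(=O)C(=C)CCC=C
F7 | step 13 | (3R,5E)-5-methyl-6-{(2S,3R)-4-methylidene-3-[(3E)-3-methylpent-3-en-1-yl]-5-oxooxolan-2-yl}hexa-1,5-dien-3-yl 2-methylidenehex-5-enoate | C=C1C(=O)O[C@@H](/C=C(\C)C[C@H](C=C)OC(=O)C(=C)CCC=C)[C@@H]1CC/C(C)=C/C
F8 | step 13 | (5R)-3-(but-3-en-1-yl)-5-{(2E)-2-methyl-3-[(2S,3R)-4-methylidene-3-[(3E)-3-methylpent-3-en-1-yl]-5-oxooxolan-2-yl]prop-2-en-1-yl}furan-2(5H)-one | C=C1C(=O)O[C@@H](/C=C(\C)C[C@@H]2C=C(CCC=C)C(=O)O2)[C@@H]1CC/C(C)=C/C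
F9 | step 14 | (5R)-5-chloro-4-methylidene-4,5-dihydroovatodiolide | C=C1C(=O)O[C@H]2/C=C(\C)C[C@@H]3C=C(CC[C@@H](Cl)C(=C)CC[C@H]12)C(=O)O3
F10 | step 12 | trans-2-(bromomethyl)-4,5-dicyclohexyl-1,3,2-dioxaborolane (one enantiomer; diol stereochemistry not shown in F10–F12) | BrCB1OC(C2CCCCC2)C(C2CCCCC2)O1
F11 | step 12 | methyl (2Z)-2-[(trans-4,5-dicyclohexyl-1,3,2-dioxaborolan-2-yl)methyl]-6-methylhepta-2,6-dienoate | COC(=O)/C(CB1OC(C2CCCCC2)C(C2CCCCC2)O1)=C\CCC(C)=C
F12 | step 12 | methyl (3R,4S,5E,8R)-4-[(trans-4,5-dicyclohexyl-1,3,2-dioxaborolan-2-yl)oxy]-6-methyl-2-methylidene-3-(3-methylbut-3-en-1-yl)-8-[(2-methylidenehex-5-enoyl)oxy]deca-5,9-dienoate | COC(=O)C(=C)[C@@H](CCC(C)=C)[C@@H](OB1OC(C2CCCCC2)C(C2CCCCC2)O1)/C=C(\C)C[C@H](C=C)OC(=O)C(=C)CCC=C
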